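(The readings were generated by integration for substances that don't exist, and the scatter is random.)

How much side product stands in the flask at 15 min, and how much target remains after a very long wait?

| flask | solid substrate | reagent | remark | time |
|---|---|---|---|---|
| Sunday's | 0.44 M | 0.792 M | run made earlier |  |
| Tuesday's | 0.99 M | 0.792 M | run made earlier |  |
| Thursday's | 0.66 M | 0.40 M | run made earlier |  |
| flask | 0.66 M | 0.792 M |  | 15 min |

- Sunday's (time / min: side product / %, target / %, solid substrate / %): 1.00: 1, 0, 99; 3.00: 2, 1, 96; 5.00: 5, 2, 93; 8.00: 6, 3, 88; 10.0: 8, 5, 86; 15.0: 13, 4, 81; 20.0: 18, 0, 77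
- Tuesday's (time / min: side product / %, target / %, solid substrate / %): 1.00: 1, 0, 99; 3.00: 3, 0, 99; 5.00: 0, 1, 97; 8.00: 2, 0, 96; 10.0: 3, 2, 95; 15.0: 5, 3, 89; 20.0: 8, 2, 85
- Thursday's (time / min: side product / %, target / %, solid substrate / %): 4.00: 0, 0, 97; 8.00: 1, 4, 93; 10.0: 4, 1, 94; 15.0: 4, 0, 87; 20.0: 2, 0, 86

(readings scatter by 1.5 percentage points)

- amount of side product at 15 min, in percent of the solid substrate charged
- amount of target if the flask were left three thousand times as long, in percent of the solid substrate charged

- solid, in amounts per volume of the solution: solid substrate
- at the start none of the solid substrate is in solution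
- what has only dissolved of solid substrate counts as not reacted

Sunday's and Tuesday's runs carry the flask's reagent charge on different solid charges, and their percentages differ, but in concentration they read 0.0792 M and 0.0792 M of side product at 20.0 min. So in these two runs [side product] is read as following time rather than the solid charge. From 10.0 min to 20.0 min these runs gain 0.00440 M min⁻¹ and 0.00495 M min⁻¹, so over that stretch a straight line, an apparent zero order, integrates at once. The side-product slope, their mean gain of [side product] per minute at 0.792 M of reagent, is 0.00468 M min⁻¹. Stepping back along it from the mean 20.0 min reading, 0.0792 M, and dividing by 0.66 M gives my own 8.46 % for the flask.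

The forecast, slightly lower than this reckoning, says 8.3 % (6 % to 10.5 %) and 15 % of target (3 % to 35 %), judging of the loss of solid that “this looks like saturation- or dissolution-limited feed”.

The flask gives 8.55 % of side product and 0 % of target. The half-life of target by conversion into over-reaction product is 80 h, long against 15 min. Between 7.50 min and 15.0 min, the flask gains 0.00449 M min⁻¹ of side product, against the slope of 0.00468 M min⁻¹.

    starting material + reagent ⇌ target (K = 0.780 M⁻¹, k = 0.0220 M⁻¹ s⁻¹)
    starting material + 2 reagent → side product (k = 0.00910 M⁻² s⁻¹)
    target → over-reaction product (k = 2.40 × 10⁻⁶ s⁻¹)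
    solid substrate ⇌ starting material, rate k4*(cs4 - [starting material]) while solid is left; crystals form when [starting material] > cs4 (solubility = 0.0600 M, k = 0.00200 s⁻¹)

Read at 25 min, the same flask should hold 15.5 % by the slope. The computed value is 15.1 %.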